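**Plan**

- Retrosynthesis: the aryl ether C–O bond is cut first (Mitsunobu with umbelliferone), then the oxirane (epoxidation of a (Z)-allylic alcohol), then the lactone acyl–O bond (acyl transfer from a lactic-acid dioxolanone). Last, the CH2–CH(O) bond joining the side chain to the lactone carbinol carbon is cut together with one C–O bond, as a retro oxa-Diels–Alder reaction.
- Enabling feature: the lactone ring oxygen, the lactone carbinol carbon (C5 of the oxolanone), the side-chain CH2, the two oxirane carbons (taken back to a (Z)-C(CH3)=CH unit) and the OCH2 carbon (raised to the acetal level) are six contiguous atoms O–C–C–C=C–C. This is a 3,6-dihydro-2H-pyran, the retron of a carbonyl–diene [4+2] cycloaddition, and inside this temporary ring the trisubstituted olefin can only be (Z).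
- Forward: (S)-lactic acid → cis-dioxolanone (temporary ring one) → allylation → ozonolysis to the aldehyde; [4+2] with 1-ethoxy-3-methylbutadiene closes the dihydropyran (temporary ring two); hydrolysis/reduction opens it to the (Z)-ene-diol; acyl transfer closes the γ-lactone and frees the tertiary alcohol; epoxidation; etherification.
- Stereochemistry: the tertiary carbinol comes from (S)-lactic acid by self-regeneration of the stereocentre; the lactone carbinol carbon from the chiral chromium catalyst of the cycloaddition; the oxirane carbons from D-(−)-diethyl tartrate; the olefin geometry from the ring.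

Key step: step 5

Remark: the (1S,2R) antipode of the chromium catalyst is specified on the assumption that its (1R,2S) antipode adds 1-alkoxybutadienes to the Re face of simple aliphatic aldehydes; the face required here is Si (C=O > CH2 > H). This assignment rests on analogy and should be confirmed on a model aldehyde.

**Route**

Step 1
Reactants: 1 (S)-lactic acid
Product: 2 (2S,5S)-2-tert-butyl-5-methyl-1,3-dioxolan-4-one (cis)
Conditions: pivalaldehyde, p-TsOH·H2O (cat.), H2SO4 (cat.), pentane, reflux with azeotropic removal of water; recrystallization from Et2O/pentane at −78 °C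
Reagents that add atoms: pivalaldehyde, CC(C)(C)C=O
Why: Acid-catalysed acetalization of the α-hydroxy acid should give the dioxolanone, the new acetal centre forming under thermodynamic control cis to the methyl group and the cis isomer being enriched by crystallization.

Step 2
Reactants: 2 (2S,5S)-2-tert-butyl-5-methyl-1,3-dioxolan-4-one; 3 allyl bromide
Product: 4 (2S,5R)-5-allyl-2-tert-butyl-5-methyl-1,3-dioxolan-4-one
Conditions: LiN(iPr)2, THF, −78 °C; then 3, −78 → −30 °C
Reagents that add atoms: none
Why: Enolate alkylation with self-regeneration of the stereocentre: the tert-butyl group shields one face of the lithium enolate, so allyl bromide should enter trans to it and the quaternary centre forms with overall retention.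

Step 3
Reactants: 4 (2S,5R)-5-allyl-2-tert-butyl-5-methyl-1,3-dioxolan-4-one
Product: 5 (2S,5R)-2-tert-butyl-5-methyl-5-(2-oxoethyl)-1,3-dioxolan-4-one
Conditions: O3, CH2Cl2, −78 °C; then PPh3, −78 °C → rt
Reagents that add atoms: ozone, [O-][O+]=O
Why: Ozonolysis with reductive work-up should cleave the terminal alkene to the aldehyde under neutral conditions that leave the acetal ester and both stereocentres untouched.

Step 4
Reactants: 6 1,1-diethoxy-3-methylbut-2-ene
Product: 7 (1E)-1-ethoxy-3-methylbuta-1,3-diene
Conditions: KHSO4 (cat.), 140–150 °C, ethanol distilled off; fractional distillation over K2CO3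
Reagents that add atoms: none
Why: Acid-catalysed 1,4-elimination of ethanol from the α,β-unsaturated acetal via the alkoxyallyl cation should give the 1-alkoxydiene, the (1E) isomer being favoured thermodynamically and the only one expected to react in step 5.

Step 5
Reactants: 5 (2S,5R)-2-tert-butyl-5-methyl-5-(2-oxoethyl)-1,3-dioxolan-4-one; 7 (1E)-1-ethoxy-3-methylbuta-1,3-diene
Product: 8 (2S,5R)-2-tert-butyl-5-{[(2S,6R)-6-ethoxy-4-methyl-3,6-dihydro-2H-pyran-2-yl]methyl}-5-methyl-1,3-dioxolan-4-one
Conditions: [CrCl(L)] (5 mol%; L = dianion of (1S,2R)-1-{[3-(1-adamantyl)-2-hydroxy-5-methylbenzylidene]amino}indan-2-ol; trivalent chromium), 7 (3 equiv), powdered 4 Å molecular sieves, neat, rt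
Reagents that add atoms: none
Why: The trivalent chromium Lewis acid binds the aldehyde oxygen and the s-cis diene adds in a concerted, asynchronous carbonyl–diene [4+2] cycloaddition (oxa-Diels–Alder), C4 of the diene bonding to the carbonyl carbon and the carbonyl oxygen to the ethoxy-bearing C1. The closest known reaction type is the hetero-Diels–Alder reaction of 1-alkoxybutadienes with unactivated aliphatic aldehydes under tridentate Schiff-base chromium catalysis. The 3,6-dihydro-2H-pyran ring is closed by the cycloaddition itself (suprafacial [4π+2π], C–C and C–O bond formed in one event), and because both allylic carbons of the new C(CH3)=CH bond are ring members the olefin is necessarily (Z). The carbinol stereocentre is set by the catalyst, whose (1S,2R) antipode is expected to expose the Si face of the aldehyde; the acetal centre follows from the endo transition state (2,6-cis) and is erased in step 6. The step needs regioselectivity, secured by the single ethoxy donor at C1 that makes C4 the nucleophilic terminus, and chemoselectivity for the aldehyde over the dioxolanone carbonyl, secured by the much lower electrophilicity and Lewis basicity of the hindered acetal ester.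

Step 6
Reactants: 8 (2S,5R)-2-tert-butyl-5-{[(2S,6R)-6-ethoxy-4-methyl-3,6-dihydro-2H-pyran-2-yl]methyl}-5-methyl-1,3-dioxolan-4-one
Product: 10 (2S,5R)-2-tert-butyl-5-[(2S,4Z)-2,6-dihydroxy-4-methylhex-4-en-1-yl]-5-methyl-1,3-dioxolan-4-one, via lactol 9 (not isolated)
Conditions: PPTS (cat.), THF/H2O 4:1, 0 °C → rt; then CeCl3·7H2O, NaBH4, MeOH, −20 °C
Reagents that add atoms: water, O
Why: Mild hydrolysis of the allylic mixed acetal to the lactol followed by Luche 1,2-reduction of its ring-opened (Z)-enal tautomer should give the (Z)-allylic alcohol, the olefin geometry being inherited from the ring and no stereocentre being created.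

Step 7
Reactants: 10 (2S,5R)-2-tert-butyl-5-[(2S,4Z)-2,6-dihydroxy-4-methylhex-4-en-1-yl]-5-methyl-1,3-dioxolan-4-one
Product: 11 (3R,5S)-3-hydroxy-5-[(2Z)-4-hydroxy-2-methylbut-2-en-1-yl]-3-methyloxolan-2-one
Conditions: DBU (0.2 equiv), CH2Cl2, rt
Reagents that add atoms: none
Why: Base-catalysed intramolecular transesterification (5-exo-trig acyl transfer of the secondary hydroxyl onto the dioxolanone carbonyl) should close the γ-lactone while the expelled hemiacetal collapses to pivalaldehyde and the free tertiary alcohol; both stereocentres are untouched, so the cis relationship of hydroxyl and side chain follows from steps 2 and 5.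

Step 8
Reactants: 11 (3R,5S)-3-hydroxy-5-[(2Z)-4-hydroxy-2-methylbut-2-en-1-yl]-3-methyloxolan-2-one
Product: 12 (3R,5R)-3-hydroxy-5-{[(2S,3R)-3-(hydroxymethyl)-2-methyloxiran-2-yl]methyl}-3-methyloxolan-2-one
Conditions: Ti(OiPr)4 (0.3 equiv), D-(−)-diethyl tartrate (0.36 equiv), t-BuOOH (anhydrous, 2 equiv), 4 Å molecular sieves, CH2Cl2, −25 °C; work-up with aqueous tartaric acid
Reagents that add atoms: tert-butyl hydroperoxide, CC(C)(C)OO
Why: Sharpless asymmetric epoxidation: with D-(−)-tartrate the titanium-bound peroxide should be delivered to the olefin face that makes the hydroxymethyl-bearing oxirane carbon (R) and, by syn addition to the (Z)-olefin, the methyl-bearing carbon (S), reagent control overriding the remote lactone centres.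

Step 9
Reactants: 12 (3R,5R)-3-hydroxy-5-{[(2S,3R)-3-(hydroxymethyl)-2-methyloxiran-2-yl]methyl}-3-methyloxolan-2-one; 13 umbelliferone (7-hydroxy-2H-chromen-2-one)
Product: 14 7-{[(2R,3S)-3-{[(2R,4R)-4-hydroxy-4-methyl-5-oxooxolan-2-yl]methyl}-3-methyloxiran-2-yl]methoxy}-2H-chromen-2-one
Conditions: PPh3, DIAD, THF, 0 °C → rt
Reagents that add atoms: none
Why: Mitsunobu etherification of the primary epoxy alcohol with the acidic phenol should form the aryl ether at a non-stereogenic carbon, leaving the oxirane, the lactone and the unreactive tertiary alcohol intact.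

**Compound list**

1 | (S)-lactic acid | C[C@H](O)C(=O)O | starting material
2 | (2S,5S)-2-tert-butyl-5-methyl-1,3-dioxolan-4-one | C[C@@H]1O[C@H](C(C)(C)C)OC1=O | intermediate
3 | allyl bromide | C=CCBr | starting material
4 | (2S,5R)-5-allyl-2-tert-butyl-5-methyl-1,3-dioxolan-4-one | C[C@]1(CC=C)O[C@H](C(C)(C)C)OC1=O | intermediate
5 | (2S,5R)-2-tert-butyl-5-methyl-5-(2-oxoethyl)-1,3-dioxolan-4-one | C[C@]1(CC=O)O[C@H](C(C)(C)C)OC1=O | intermediate
6 | 1,1-diethoxy-3-methylbut-2-ene | CCOC(OCC)C=C(C)C | starting material
7 | (1E)-1-ethoxy-3-methylbuta-1,3-diene | CCO/C=C/C(C)=C | intermediate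
8 | (2S,5R)-2-tert-butyl-5-{[(2S,6R)-6-ethoxy-4-methyl-3,6-dihydro-2H-pyran-2-yl]methyl}-5-methyl-1,3-dioxolan-4-one | C[C@]1(C[C@@H]2CC(C)=C[C@H](OCC)O2)O[C@H](C(C)(C)C)OC1=O | intermediate
9 | (2S,5R)-2-tert-butyl-5-{[(2S)-6-hydroxy-4-methyl-3,6-dihydro-2H-pyran-2-yl]methyl}-5-methyl-1,3-dioxolan-4-one (lactol, both anomers) | C[C@]1(C[C@@H]2CC(C)=CC(O)O2)O[C@H](C(C)(C)C)OC1=O | intermediate
10 | (2S,5R)-2-tert-butyl-5-[(2S,4Z)-2,6-dihydroxy-4-methylhex-4-en-1-yl]-5-methyl-1,3-dioxolan-4-one | C[C@]1(C[C@@H](O)C/C(C)=C\CO)O[C@H](C(C)(C)C)OC1=O | intermediate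
11 | (3R,5S)-3-hydroxy-5-[(2Z)-4-hydroxy-2-methylbut-2-en-1-yl]-3-methyloxolan-2-one | C[C@@]1(O)C[C@H](C/C(C)=C\CO)OC1=O | intermediate
12 | (3R,5R)-3-hydroxy-5-{[(2S,3R)-3-(hydroxymethyl)-2-methyloxiran-2-yl]methyl}-3-methyloxolan-2-one | C[C@@]1(O)C[C@H](C[C@]2(C)O[C@@H]2CO)OC1=O | intermediate
13 | umbelliferone (7-hydroxy-2H-chromen-2-one) | Oc1ccc2ccc(=O)oc2c1 | starting material
14 | 7-{[(2R,3S)-3-{[(2R,4R)-4-hydroxy-4-methyl-5-oxooxolan-2-yl]methyl}-3-methyloxiran-2-yl]methoxy}-2H-chromen-2-one | C[C@@]1(O)C[C@H](C[C@]2(C)O[C@@H]2COc2ccc3ccc(=O)oc3c2)OC1=O | target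

**Summary**

Total step count: 9. Longest linear sequence: 8 steps (steps 1, 2, 3, 5, 6, 7, 8, 9); step 4 prepares the diene on a side branch.

Steps most likely to fail:

Step 5. The cycloaddition of a hindered, enolizable aldehyde with a mono-oxygenated diene may be slow, and a mismatched pairing of the catalyst with the dioxolanone stereocentres may erode control of the aldehyde face. The fallback sets out from 5 and returns at lactol 9; it uses a doubly activated diene and installs the C-methyl group afterwards. Aldehyde 5 is combined with (E)-1-methoxy-3-(trimethylsilyloxy)buta-1,3-diene under catalysis by [Cr(salen)]BF4 (salen = dianion of N,N'-bis(3,5-di-tert-butylsalicylidene)cyclohexane-1,2-diamine; trivalent chromium; antipode chosen for Si-face addition) to give the silyl enol ether cycloadduct F1. Trifluoroacetic acid converts it, with loss of methanol and of the silyl group, into the 2,3-dihydro-4H-pyran-4-one F2. Chemoselective 1,2-addition of MeLi/CeCl3 at −78 °C to the ketone gives the tertiary allylic alcohol F3. PPTS in aqueous THF then brings about the Ferrier-type allylic transposition to lactol 9, which is reduced as in step 6.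

Step 6. The transient (Z)-hydroxy-enal may isomerize to the (E)-enal or dehydrate to a dienal, and premature acyl transfer may be followed by over-reduction of the α-hydroxy lactone. The fallback sets out from 8 and returns at 11; it keeps the (Z)-olefin locked in a ring at the ester oxidation level until the lactone switch is complete. Direct oxidation of the cyclic acetal 8 with CrO3/H2SO4 in acetone gives the α,β-unsaturated δ-lactone F4. LiOH in aqueous THF opens both acyl groups, and acidification to pH 2–3 should close the five-membered lactone preferentially (non-conjugated acceptor, gem-disubstituted α-carbon) to give the (Z)-enoic acid lactone F5. Activation with isobutyl chloroformate/N-methylmorpholine at −15 °C gives the mixed carbonic anhydride F6, and NaBH4 reduces it to 11.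

Step 8. The titanium Lewis acid may promote 6-exo opening of the new oxirane at its tertiary carbon by the cis tertiary hydroxyl, and the α-hydroxy lactone may displace tartrate from titanium and lower the facial selectivity on the slow-reacting (Z)-olefin. The fallback sets out from 10 and returns at 12; the epoxidation is moved ahead of the lactonization, while the tertiary oxygen is still masked in the dioxolanone. Diol 10 is epoxidized with Ti(OiPr)4/D-(−)-diethyl tartrate/t-BuOOH to the epoxy diol F7, whose secondary hydroxyl can reach the oxirane only through disfavoured 4-exo or 5-endo modes. DBU-induced acyl transfer as in step 7 then gives 12.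

Further compounds
F1 | step 5 | (2S,5R)-2-tert-butyl-5-{[6-methoxy-4-(trimethylsilyloxy)-3,6-dihydro-2H-pyran-2-yl]methyl}-5-methyl-1,3-dioxolan-4-one (Si-face cycloadduct) | C[C@]1(C[C@@H]2CC(O[Si](C)(C)C)=CC(OC)O2)O[C@H](C(C)(C)C)OC1=O
F2 | step 5 | (2S,5R)-2-tert-butyl-5-methyl-5-{[(2R)-4-oxo-3,4-dihydro-2H-pyran-2-yl]methyl}-1,3-dioxolan-4-one | C[C@]1(C[C@@H]2CC(=O)C=CO2)O[C@H](C(C)(C)C)OC1=O
F3 | step 5 | (2S,5R)-2-tert-butyl-5-{[(2S)-4-hydroxy-4-methyl-3,4-dihydro-2H-pyran-2-yl]methyl}-5-methyl-1,3-dioxolan-4-one (carbinol epimers) | C[C@]1(C[C@@H]2CC(C)(O)C=CO2)O[C@H](C(C)(C)C)OC1=O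
F4 | step 6 | (2S,5R)-2-tert-butyl-5-methyl-5-{[(2S)-4-methyl-6-oxo-3,6-dihydro-2H-pyran-2-yl]methyl}-1,3-dioxolan-4-one | C[C@]1(C[C@@H]2CC(C)=CC(=O)O2)O[C@H](C(C)(C)C)OC1=O
F5 | step 6 | (2Z)-4-[(2S,4R)-4-hydroxy-4-methyl-5-oxooxolan-2-yl]-3-methylbut-2-enoic acid | C[C@@]1(O)C[C@H](C/C(C)=C\C(=O)O)OC1=O
F6 | step 6 | mixed anhydride of F5 with isobutyl hydrogen carbonate | C[C@@]1(O)C[C@H](C/C(C)=C\C(=O)OC(=O)OCC(C)C)OC1=O
F7 | step 8 | (2S,5R)-2-tert-butyl-5-{(2S)-2-hydroxy-3-[(2S,3R)-3-(hydroxymethyl)-2-methyloxiran-2-yl]propyl}-5-methyl-1,3-dioxolan-4-one | C[C@]1(C[C@@H](O)C[C@]2(C)O[C@@H]2CO)O[C@H](C(C)(C)C)OC1=O
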